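## Analysis of the target

Compound 19 is a flavan. Ring A is fused to the oxygen heterocycle (ring C), C2 carries a 4-hydroxyphenyl group (ring B), C7 a hydroxyl, and C4 a pentasubstituted benzene (ring D). Ring D has hydroxyls on C2'', C4'' and C6'', the dodecanoyl group on C3'' and hydrogen on C5''. The two stereocentres, C2 and C4, are both R and stand 1,3-cis across ring C, so both aryl groups can sit pseudo-equatorial on the half-chair. The molecule is a pentaphenol and is sensitive to air and to acid. O1–C2 is a benzylic ether para to an oxygen substituent, and C4 is doubly benzylic and bonded to a phloroglucinol-type ring, so both the heterocycle and the C4–C1'' bond can ionise. The difficulty is threefold: the acyl group must sit at one defined position of ring D, three electron-rich rings would compete in any electrophilic substitution, and C2 and C4 must be set cis in one absolute sense. The plan rests on the substitution pattern of ring D. Going round from C1'', the atoms C6''(O), C5''(H) and C4''(O) are those of a 1,3-dioxygenated butadiene whose terminus is C1'', and C2''(O)–C3''(acyl) are those of a 1-alkoxy alkynyl ketone.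

## Retrosynthetic reasoning

**19 to 18.** The last disconnection removes protecting groups only. The C7 and C4' phenols are held as benzyl ethers and the C2'' oxygen as the ethyl ether that the ring construction delivers; C4''–OH and C6''–OH are already free in 18. The ethyl ether is ortho to the ketone, so a boron Lewis acid can cleave it through a six-membered chelate, and the same reagent removes aryl benzyl ethers when a cation scavenger is present. One operation therefore leads to 19, and no C–C bond is made on the flavan after ring D exists.

**18 to 10 and 15.** Ring D is cut at C1''–C2'' and C3''–C4''. This is the only pair of cuts that gives two fragments in which every ring D substituent is already in place: diene 10 brings the chroman on its terminus (C1''), a silyloxy group (C6'') and a ketene acetal carbon (C4''), and ynone 15 brings the ethoxy group (C2'') and the acyl group (C3''). The forward reaction has to join the hindered diene terminus to the ethoxy-bearing alkyne carbon, close the ring at the ketene acetal carbon and aromatise by loss of the methoxy and silyl groups. No stereocentre is made, and the regiochemistry follows from the polarity of the partners. The C6'' oxygen is carried as a trimethylsilyl enol ether and not as an alkyl enol ether: O-alkylation of a β-keto ester with a benzyl halide competes with C-alkylation, whereas O-silylation is clean, makes the diene more nucleophilic, and leaves a group that falls off on work-up.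

**15 to 11 and 12.** The ynone is cut between the alkyne and the carbonyl carbon. The acetylide 13 of 11 adds to aldehyde 12 and the propargylic alcohol 14 is oxidised under neutral conditions, which the acid-sensitive ynol ether requires.

**10 to 8.** The diene is the twofold O-silylation product of β-keto ester 8, by way of the enol ether 9. No skeletal bond is involved, and the chroman C4–H is not acidic enough to interfere.

**8 to 7.** The bond between the ketone carbon and the ester methylene is cut. An acetate enolate acylated by ester 7 gives 8 in one step. C4 is β to the reacting carbonyl and cannot epimerise.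

**7 to 6.** The C4 stereocentre is traced back to the alkene of 6. Addition of hydrogen anti to the C2 aryl group puts the side chain cis to it, so C2 controls C4.

**6 to 4.** The C4–CH2 bond is cut. The ketone of 4 is conjugated with O1 and O7 and is a poor electrophile, and any enolate of 4 can expel the O1 phenoxide (retro-oxa-Michael), which would racemise C2. The carbonyl is therefore turned into enol triflate 5 without a free enolate, and the ester arm is attached by cross-coupling of a zinc ester enolate. A flavone was also weighed as the source of the heterocycle. It would need olefination at a γ-pyrone carbonyl and a twofold enantioselective hydrogenation of a 4-ylidene-4H-chromene, and neither can be relied on, so it was set aside.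

**4 to 2 and 3.** The C2–aryl bond is cut. Catalytic asymmetric conjugate addition of boronic acid 3 to chromone 2 sets C2 in the R configuration.

**2 to 1.** Benzylation of the commercial hydroxychromone 1.

## Alternatives that were turned down

**Alternative 1: ring A and ring C by (2+2+2) cycloaddition.** Ring A is cut at C4a–C8a, C7–C8 and C5–C6. In the forward step a ruthenium catalyst would join the two alkynes of diyne A1 (an ethynyl ether on the C2 oxygen and a silylalkyne on C4) with the alkynylboronate A2 (ethynylboronic acid pinacol ester). This closes rings A and C together and gives A3, the cis chroman with boron on C7 and silicon on C5.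
- For: two rings and three C–C bonds form in one neutral catalytic step, ring D arrives intact, and the boron marks C7 for oxidation. On convergence and bonds per step it is stronger than the chosen route.
- Against: both stereocentres must be set in the open chain of A1 by separate asymmetric steps. The ethynyl ether of a para-oxygenated benzylic alcohol is fragile. After the key step the C–B bond must be oxidised and the C–Si bond removed. Ring D of A3 still lacks the dodecanoyl group, so a late Friedel–Crafts acylation on an acid-labile flavan remains.
- Comparison: the chosen route gives up the double ring closure but places the acyl group and all three oxygens of ring D by construction, and only one operation follows its key step.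

**Alternative 2: flavylium and resorcinol, bridged ketal as relay.** The cuts are C4–C4a and O1–C2. The flavylium cation A4, whose benzo ring is ring D and which already holds C2, C3, C4 and ring B, would be paired with a chiral phosphate and attacked at C4 by resorcinol A5. The neighbouring hydroxyl then closes onto C2 to give the bridged ketal A6, a 2,8-dioxabicyclo[3.3.1]nonane. Reductive opening of the C2–O bond to ring D, with hydride entering anti to the bridge, would give the cis flavan.
- For: it is the shortest of the four routes, needs few protecting groups, carries the acyl group from the start, and relays the relative configuration through the bicycle. On step count it is clearly ahead of the chosen route.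
- Against: the absolute sense depends on ion pairing of a phosphate with a polyhydroxylated flavylium ion, which can lose a proton to a neutral quinoidal base and so loosen the pair. The ketal has two aryl–O–C2 bonds and only the one to ring D may break. The reduction needs acid on a 4-arylflavan. A4 itself requires a regiodefined formyl acylphloroglucinol.
- Comparison: the chosen route is longer, but its absolute configuration comes from an established catalytic arylation and there is no ambiguity about which ring becomes ring A.

**Alternative 3: ortho-quinone methide and vinylphenol.** The cuts are C3–C4 and O1–C2. A chiral BINOL-derived phosphoric acid would dehydrate benzhydrol A7 to the ring A ortho-quinone methide, which takes up 4-vinylphenol A8 in a (4+2) annulation to give chroman A9.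
- For: both stereocentres are set in one catalytic step with the cis relationship built in. The reaction type is better precedented than the key step chosen here. It is the strongest alternative on step economy and stereocontrol.
- Against: the quinone methide carbon carries a 2,4,6-trioxygenated aryl group, which is twisted and hindered and stabilises the cation so well that the ion pair with the catalyst may be loose. Ring D of A9 has no acyl group, so the dodecanoyl group must be introduced late by electrophilic substitution, with rings A, B and D competing and the flavan exposed to acid. An acyl group placed on A7 beforehand would deactivate and crowd the cation.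
- Comparison: the chosen route answers exactly the question this alternative leaves open, the position of the acyl group, and needs no electrophilic chemistry on the flavan. It pays with more steps and an untested ring construction.

Key step: step 11

Assumption: the (S)-tert-butyl pyridine-oxazoline ligand is taken to deliver the aryl group in step 2 to the enone face that gives the 2R ketone, as it does with cyclic enones; if the sense is the opposite, the (R)-ligand is used.

## Route

Steps are numbered by branch. In practice ynone 15 (steps 9 and 10) is prepared before diene 10, which is used as soon as it is made.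

Step 1
Reactants: 1 7-hydroxy-4H-chromen-4-one
Product: 2 7-(benzyloxy)-4H-chromen-4-one
Conditions: BnBr (1.2 equiv), K2CO3, DMF, 23 °C
Reagents that add atoms: benzyl bromide, BrCc1ccccc1
Why: Williamson ether synthesis; the C7 phenol is a vinylogous acid and is alkylated cleanly with carbonate as base.

Step 2
Reactants: 2 7-(benzyloxy)-4H-chromen-4-one; 3 [4-(benzyloxy)phenyl]boronic acid
Product: 4 (2R)-7-(benzyloxy)-2-[4-(benzyloxy)phenyl]-2,3-dihydro-4H-chromen-4-one
Conditions: Pd(OCOCF3)2 (5 mol%), (S)-4-tert-butyl-2-(pyridin-2-yl)-4,5-dihydrooxazole (6 mol%), NH4PF6 (30 mol%), H2O (5 equiv), 3 (2 equiv), ClCH2CH2Cl, 60 °C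
Reagents that add atoms: none
Why: Asymmetric conjugate addition of an arylboronic acid to a chromone, catalysed by a divalent palladium pyridine-oxazoline complex, which is known for chromones. The tert-butyl group of the ligand shields one enone face during aryl insertion, so C2 should form in the R configuration. The near-neutral medium avoids retro-oxa-Michael racemisation.

Step 3
Reactants: 4 (2R)-7-(benzyloxy)-2-[4-(benzyloxy)phenyl]-2,3-dihydro-4H-chromen-4-one
Product: 5 (2R)-7-(benzyloxy)-2-[4-(benzyloxy)phenyl]-2H-chromen-4-yl trifluoromethanesulfonate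
Conditions: Tf2O (1.3 equiv), 2,6-di-tert-butyl-4-methylpyridine (1.5 equiv), CH2Cl2, −78 → 0 °C, dark
Reagents that add atoms: trifluoromethanesulfonic anhydride, FC(F)(F)S(=O)(=O)OS(=O)(=O)C(F)(F)F
Why: Enol triflate formation from an aryl ketone: O-triflylation of the electron-rich carbonyl, then loss of a C3 proton to the hindered pyridine. No free enolate forms, so the O1 phenoxide cannot be expelled and C2 keeps its configuration.

Step 4
Reactants: 5 (2R)-7-(benzyloxy)-2-[4-(benzyloxy)phenyl]-2H-chromen-4-yl trifluoromethanesulfonate
Product: 6 ethyl 2-[(2R)-7-(benzyloxy)-2-[4-(benzyloxy)phenyl]-2H-chromen-4-yl]acetate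
Conditions: BrZnCH2CO2Et (0.5 M in THF, 2 equiv), Pd2(dba)3 (2.5 mol%), XPhos (6 mol%), THF, 23 °C, dark
Reagents that add atoms: (2-ethoxy-2-oxoethyl)zinc bromide, CCOC(=O)C[Zn]Br
Why: Negishi-type cross-coupling of a Reformatsky reagent with an alkenyl triflate (oxidative addition to zerovalent palladium, transmetalation of the zinc enolate, reductive elimination). It avoids addition to the weakly electrophilic ketone and fixes the alkene in the ring. Ambient temperature and exclusion of light keep the 2H-chromene from electrocyclic ring opening.

Step 5
Reactants: 6 ethyl 2-[(2R)-7-(benzyloxy)-2-[4-(benzyloxy)phenyl]-2H-chromen-4-yl]acetate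
Product: 7 ethyl 2-[(2R,4S)-7-(benzyloxy)-2-[4-(benzyloxy)phenyl]chroman-4-yl]acetate
Conditions: H2 (1 atm), PtO2 (5 mol%), EtOAc, 23 °C, dark
Reagents that add atoms: none
Why: Heterogeneous syn-hydrogenation of the trisubstituted styrenic alkene. The catalyst should bind the face anti to the C2 aryl group, so the new C4–H is trans to that aryl and the side chain cis to it (4S by name, the spatial arrangement of the target). Platinum is used instead of palladium to spare the aryl benzyl ethers and the benzylic O1–C2 bond.

Step 6
Reactants: 7 ethyl 2-[(2R,4S)-7-(benzyloxy)-2-[4-(benzyloxy)phenyl]chroman-4-yl]acetate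
Product: 8 methyl 4-[(2R,4S)-7-(benzyloxy)-2-[4-(benzyloxy)phenyl]chroman-4-yl]-3-oxobutanoate
Conditions: LDA (3.3 equiv), MeOAc (3.5 equiv), THF, −78 °C; then 7, −78 → −30 °C; aq NH4Cl
Reagents that add atoms: methyl acetate, CC(=O)OC
Why: Crossed Claisen condensation: the lithium enolate of methyl acetate adds to the ethyl ester and expels ethoxide. The β-keto ester is deprotonated as it forms, which drives the reaction and protects the product. C4 is β to the reacting carbonyl and cannot epimerise.

Step 7
Reactants: 8 methyl 4-[(2R,4S)-7-(benzyloxy)-2-[4-(benzyloxy)phenyl]chroman-4-yl]-3-oxobutanoate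
Product: 9 methyl (2Z)-4-[(2R,4S)-7-(benzyloxy)-2-[4-(benzyloxy)phenyl]chroman-4-yl]-3-[(trimethylsilyl)oxy]but-2-enoate
Conditions: TMSCl (1.5 equiv), Et3N (1.6 equiv), toluene, 23 °C; filtered under Ar, used crude
Reagents that add atoms: chlorotrimethylsilane, C[Si](C)(C)Cl
Why: O-silylation of the enol of a β-keto ester, the standard first stage towards 1,3-bis(silyloxy) dienes. The geometry of the enol ether is of no consequence, because this double bond becomes the central single bond of the diene.

Step 8
Reactants: 9 methyl (2Z)-4-[(2R,4S)-7-(benzyloxy)-2-[4-(benzyloxy)phenyl]chroman-4-yl]-3-[(trimethylsilyl)oxy]but-2-enoate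
Product: 10 (2R,4S)-7-(benzyloxy)-2-[4-(benzyloxy)phenyl]-4-[(1Z,3Z)-4-methoxy-2,4-bis(trimethylsilyloxy)buta-1,3-dien-1-yl]chroman
Conditions: LDA (1.5 equiv), THF, −78 °C; TMSCl (1.8 equiv), −78 → 20 °C; pentane, filtered under Ar, used at once
Reagents that add atoms: chlorotrimethylsilane, C[Si](C)(C)Cl
Why: Kinetic γ-deprotonation of the β-silyloxy enoate gives the extended dienolate, which is silylated on oxygen; this is the known second stage of the preparation of 4-substituted 1-methoxy-1,3-bis(silyloxy) dienes. The chroman C4–H and C2–H are not acidic enough to compete at −78 °C.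

Step 9
Reactants: 11 ethoxyethyne; 12 dodecanal
Product: 14 1-ethoxytetradec-1-yn-3-ol (racemic), via lithium ethoxyacetylide 13 (not isolated)
Conditions: 11 (1.3 equiv, solution in hexanes), n-BuLi (1.2 equiv), THF, −78 °C; then 12, −78 → 0 °C; aq NH4Cl
Reagents that add atoms: none
Why: Deprotonation of the terminal alkyne and 1,2-addition of the acetylide to the aldehyde. The carbinol stereocentre is removed in the next step, so the racemate is used.

Step 10
Reactants: 14 1-ethoxytetradec-1-yn-3-ol
Product: 15 1-ethoxytetradec-1-yn-3-one
Conditions: activated MnO2 (15 equiv), CH2Cl2, 23 °C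
Reagents that add atoms: none
Why: Oxidation of a propargylic alcohol with manganese dioxide. The neutral, heterogeneous conditions spare the ynol ether, which acid would divert into Meyer–Schuster rearrangement or hydration.

Step 11
Reactants: 10 (2R,4S)-7-(benzyloxy)-2-[4-(benzyloxy)phenyl]-4-[(1Z,3Z)-4-methoxy-2,4-bis(trimethylsilyloxy)buta-1,3-dien-1-yl]chroman; 15 1-ethoxytetradec-1-yn-3-one
Product: 18 1-{3-[(2R,4R)-7-(benzyloxy)-2-[4-(benzyloxy)phenyl]chroman-4-yl]-2-ethoxy-4,6-dihydroxyphenyl}dodecan-1-one, via cyclohexadiene cycloadduct 16 (not isolated), via aryl trimethylsilyl ether 17 (not isolated)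
Conditions: 15 (1.5 equiv), toluene (0.5 M), Ar, dark, 23 → 70 °C; then 0.1 M HCl, THF, 0 °C, 10 min
Reagents that add atoms: none
Why: Proposed new method: diene 10 is most nucleophilic at its substituted terminus (the carbon bearing the chroman, future C1'') and ynone 15 is most electrophilic at the ethoxy-bearing alkyne carbon, so the first bond (C1''–C2'') should form there in a Mukaiyama–Michael-like event; the resulting allenolate then attacks the oxygen-stabilised cation at the ketene acetal carbon (C3''–C4''), a net intermolecular (4+2) cycloaddition that closes ring D as a six-membered carbocycle. The closest known reaction type is the Diels–Alder reaction and aromatisation of 1-alkoxy-3-silyloxy and 1,3-bis(silyloxy) dienes with acetylenic ketones and esters; a 1-alkoxy ynone as the two-carbon partner and a diene terminus bearing a secondary carbon have not been shown in it. Cycloadduct 16 holds a mixed methyl silyl ketal and a hydrogen on the chroman-bearing ring carbon, so it should lose methoxytrimethylsilane and tautomerise to phenol 17, and dilute acid then removes the remaining aryl silyl group. No stereocentre is created, because the two sp3 ring carbons of 16 become aromatic, and C2 and C4 of the chroman are untouched because C4–H is not activated and the medium is neutral until the brief work-up. The selectivity needed is regiochemical (ethoxy next to the chroman-bearing carbon, acyl next to the new hydroxyl) and is secured by the matched polarisation of the two partners.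

Step 12
Reactants: 18 1-{3-[(2R,4R)-7-(benzyloxy)-2-[4-(benzyloxy)phenyl]chroman-4-yl]-2-ethoxy-4,6-dihydroxyphenyl}dodecan-1-one
Product: 19 1-{2,4,6-trihydroxy-3-[(2R,4R)-7-hydroxy-2-(4-hydroxyphenyl)chroman-4-yl]phenyl}dodecan-1-one
Conditions: BCl3 (1 M in CH2Cl2, 8 equiv), C6HMe5 (8 equiv), CH2Cl2, −78 → 0 °C; MeOH quench at −78 °C
Reagents that add atoms: none
Why: Lewis acid dealkylation: BCl3 activates the aryl benzyl ethers and pentamethylbenzene takes up the benzyl cations by Friedel–Crafts capture, which prevents C-benzylation of rings A and D. The ethyl ether ortho to the ketone is cleaved through a six-membered boron chelate by chloride attack on the ethyl group, helped by the twist that the neighbouring chroman imposes on the ethoxy group. Low temperature is meant to keep the O1–C2 ether and the C4–C1'' bond intact.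

## Compound list

1 | 7-hydroxy-4H-chromen-4-one | O=c1ccoc2cc(O)ccc12 | starting material
2 | 7-(benzyloxy)-4H-chromen-4-one | O=c1ccoc2cc(OCc3ccccc3)ccc12 | intermediate
3 | [4-(benzyloxy)phenyl]boronic acid | OB(O)c1ccc(OCc2ccccc2)cc1 | starting material
4 | (2R)-7-(benzyloxy)-2-[4-(benzyloxy)phenyl]-2,3-dihydro-4H-chromen-4-one | O=C1C[C@H](c2ccc(OCc3ccccc3)cc2)Oc2cc(OCc3ccccc3)ccc21 | intermediate
5 | (2R)-7-(benzyloxy)-2-[4-(benzyloxy)phenyl]-2H-chromen-4-yl trifluoromethanesulfonate | O=S(=O)(OC1=C[C@H](c2ccc(OCc3ccccc3)cc2)Oc2cc(OCc3ccccc3)ccc21)C(F)(F)F | intermediate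
6 | ethyl 2-[(2R)-7-(benzyloxy)-2-[4-(benzyloxy)phenyl]-2H-chromen-4-yl]acetate | CCOC(=O)CC1=C[C@H](c2ccc(OCc3ccccc3)cc2)Oc2cc(OCc3ccccc3)ccc21 | intermediate
7 | ethyl 2-[(2R,4S)-7-(benzyloxy)-2-[4-(benzyloxy)phenyl]chroman-4-yl]acetate | CCOC(=O)C[C@@H]1C[C@H](c2ccc(OCc3ccccc3)cc2)Oc2cc(OCc3ccccc3)ccc21 | intermediate
8 | methyl 4-[(2R,4S)-7-(benzyloxy)-2-[4-(benzyloxy)phenyl]chroman-4-yl]-3-oxobutanoate | COC(=O)CC(=O)C[C@@H]1C[C@H](c2ccc(OCc3ccccc3)cc2)Oc2cc(OCc3ccccc3)ccc21 | intermediate
9 | methyl (2Z)-4-[(2R,4S)-7-(benzyloxy)-2-[4-(benzyloxy)phenyl]chroman-4-yl]-3-[(trimethylsilyl)oxy]but-2-enoate | COC(=O)/C=C(\O[Si](C)(C)C)C[C@@H]1C[C@H](c2ccc(OCc3ccccc3)cc2)Oc2cc(OCc3ccccc3)ccc21 | intermediate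
10 | (2R,4S)-7-(benzyloxy)-2-[4-(benzyloxy)phenyl]-4-[(1Z,3Z)-4-methoxy-2,4-bis(trimethylsilyloxy)buta-1,3-dien-1-yl]chroman | CO/C(O[Si](C)(C)C)=C/C(O[Si](C)(C)C)=C/[C@@H]1C[C@H](c2ccc(OCc3ccccc3)cc2)Oc2cc(OCc3ccccc3)ccc21 | intermediate
11 | ethoxyethyne | CCOC#C | starting material
12 | dodecanal | CCCCCCCCCCCC=O | starting material
13 | lithium ethoxyacetylide | CCOC#C[Li] | intermediate
14 | 1-ethoxytetradec-1-yn-3-ol (racemic) | CCOC#CC(O)CCCCCCCCCCC | intermediate
15 | 1-ethoxytetradec-1-yn-3-one | CCOC#CC(=O)CCCCCCCCCCC | intermediate
16 | 1-{3-[(2R,4S)-7-(benzyloxy)-2-[4-(benzyloxy)phenyl]chroman-4-yl]-2-ethoxy-6-methoxy-4,6-bis(trimethylsilyloxy)cyclohexa-1,4-dien-1-yl}dodecan-1-one (ring carbons 3 and 6 unassigned) | CCCCCCCCCCCC(=O)C1=C(OCC)C([C@@H]2C[C@H](c3ccc(OCc4ccccc4)cc3)Oc3cc(OCc4ccccc4)ccc32)C(O[Si](C)(C)C)=CC1(OC)O[Si](C)(C)C | intermediate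
17 | 1-{3-[(2R,4R)-7-(benzyloxy)-2-[4-(benzyloxy)phenyl]chroman-4-yl]-2-ethoxy-6-hydroxy-4-(trimethylsilyloxy)phenyl}dodecan-1-one | CCCCCCCCCCCC(=O)c1c(O)cc(O[Si](C)(C)C)c([C@@H]2C[C@H](c3ccc(OCc4ccccc4)cc3)Oc3cc(OCc4ccccc4)ccc32)c1OCC | intermediate
18 | 1-{3-[(2R,4R)-7-(benzyloxy)-2-[4-(benzyloxy)phenyl]chroman-4-yl]-2-ethoxy-4,6-dihydroxyphenyl}dodecan-1-one | CCCCCCCCCCCC(=O)c1c(O)cc(O)c([C@@H]2C[C@H](c3ccc(OCc4ccccc4)cc3)Oc3cc(OCc4ccccc4)ccc32)c1OCC | intermediate
19 | 1-{2,4,6-trihydroxy-3-[(2R,4R)-7-hydroxy-2-(4-hydroxyphenyl)chroman-4-yl]phenyl}dodecan-1-one | CCCCCCCCCCCC(=O)c1c(O)cc(O)c([C@@H]2C[C@H](c3ccc(O)cc3)Oc3cc(O)ccc32)c1O | target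

## Step count and least certain steps

Total step count: 12. Longest linear sequence: 10 steps (steps 1 to 8, 11 and 12); ynone 15 comes from a two-step side branch (steps 9 and 10).

**Step 11 (key step).**
- What may go wrong: the donor-substituted alkyne may be too weak a partner for ring closure, so that conjugate addition stops at an open-chain adduct; the ketene acetal may add in a (2+2) sense; the diene may hydrolyse; or the chroman on the diene terminus may slow the first bond formation.
- Fallback (known chemistry, gives up the arene construction): it sets out from 4 and returns at 19. Reduction of 4 with NaBH4 gives the cis alcohol (2R,4R)-7-(benzyloxy)-2-[4-(benzyloxy)phenyl]chroman-4-ol F1. F1 is ionised with a catalytic Brønsted acid in dioxane in the presence of 1-(2,4,6-trihydroxyphenyl)dodecan-1-one F2, a known acylphloroglucinol. This classical flavan-4-ol arylation should give 1-{3-[(2R,4R)-7-(benzyloxy)-2-[4-(benzyloxy)phenyl]chroman-4-yl]-2,4,6-trihydroxyphenyl}dodecan-1-one F3 together with its C4 epimer, which has to be separated. Hydrogenolysis of F3 (H2, Pd(OH)2 on carbon, EtOAc–MeOH) gives 19. The price is loss of stereocontrol at C4 and the return of electrophilic substitution on the flavan.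

**Step 12.**
- What may go wrong: the Lewis acid may ionise the O1–C2 benzylic ether (ring opening, epimerisation at C2, capture by the scavenger) or the C4–C1'' bond before the ethyl ether is cleaved.
- Fallback: it sets out from 18 and returns at 19. Hydrogenolysis of 18 (H2, Pd(OH)2 on carbon) removes the two benzyl groups and gives 1-{2-ethoxy-4,6-dihydroxy-3-[(2R,4R)-7-hydroxy-2-(4-hydroxyphenyl)chroman-4-yl]phenyl}dodecan-1-one F4. The chelated ethyl ether of F4 is then cleaved nucleophilically with MgI2 etherate in warm toluene–THF, where iodide attacks the ethyl group of the magnesium chelate. This gives 19 without a strong Lewis acid.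

**Step 2.**
- What may go wrong: slow insertion into the electron-rich 7-alkoxychromone, protodeboronation of the electron-rich boronic acid, or incomplete enantioselectivity.
- Fallback: it sets out from 2 and 3 and returns at 4. The same addition with an achiral ligand (Pd(OCOCF3)2 with 2,2'-bipyridine) gives racemic 7-(benzyloxy)-2-[4-(benzyloxy)phenyl]-2,3-dihydro-4H-chromen-4-one F5. Kinetic resolution of F5 by asymmetric transfer hydrogenation follows, using a trivalent rhodium complex Cp*RhCl(TsDPEN) of the configuration that reduces the 2S ketone faster, with HCO2H–Et3N. It converts the unwanted enantiomer into (2S,4S)-7-(benzyloxy)-2-[4-(benzyloxy)phenyl]chroman-4-ol F6, which is separated, and leaves 4.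

**Step 4.**
- What may go wrong: slow transmetalation of the zinc enolate, reduction of the triflate, or migration of the alkene during coupling.
- Fallback: it sets out from 4 and returns at 6. Reformatsky addition (Zn, ethyl bromoacetate, THF) to the ketone gives ethyl 2-[(2R)-7-(benzyloxy)-2-[4-(benzyloxy)phenyl]-4-hydroxychroman-4-yl]acetate F7 as a mixture of C4 epimers. Dehydration of F7 with SOCl2 and pyridine at 0 °C gives 6; any exocyclic alkene isomer is hydrogenated to the same ester 7. The risk taken in exchange is opening of the heterocycle by the basic zinc enolate.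

**Step 5.**
- What may go wrong: partial hydrogenolysis of the benzyl ethers, or incomplete facial selectivity.
- Fallback: it sets out from 6 and returns at 7. Hydrogenation over Pd on carbon, which is known to give cis flavans from 4-substituted flav-3-enes, is allowed to remove the benzyl groups as well and gives ethyl 2-[(2R,4S)-7-hydroxy-2-(4-hydroxyphenyl)chroman-4-yl]acetate F8. F8 is benzylated again (BnBr, K2CO3, DMF) to 7.

## Further compounds

F1 | step 11 | (2R,4R)-7-(benzyloxy)-2-[4-(benzyloxy)phenyl]chroman-4-ol | O[C@@H]1C[C@H](c2ccc(OCc3ccccc3)cc2)Oc2cc(OCc3ccccc3)ccc21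
F2 | step 11 | 1-(2,4,6-trihydroxyphenyl)dodecan-1-one | CCCCCCCCCCCC(=O)c1c(O)cc(O)cc1O
F3 | step 11 | 1-{3-[(2R,4R)-7-(benzyloxy)-2-[4-(benzyloxy)phenyl]chroman-4-yl]-2,4,6-trihydroxyphenyl}dodecan-1-one | CCCCCCCCCCCC(=O)c1c(O)cc(O)c([C@@H]2C[C@H](c3ccc(OCc4ccccc4)cc3)Oc3cc(OCc4ccccc4)ccc32)c1O
F4 | step 12 | 1-{2-ethoxy-4,6-dihydroxy-3-[(2R,4R)-7-hydroxy-2-(4-hydroxyphenyl)chroman-4-yl]phenyl}dodecan-1-one | CCCCCCCCCCCC(=O)c1c(O)cc(O)c([C@@H]2C[C@H](c3ccc(O)cc3)Oc3cc(O)ccc32)c1OCC
F5 | step 2 | racemic 7-(benzyloxy)-2-[4-(benzyloxy)phenyl]-2,3-dihydro-4H-chromen-4-one | O=C1CC(c2ccc(OCc3ccccc3)cc2)Oc2cc(OCc3ccccc3)ccc21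
F6 | step 2 | (2S,4S)-7-(benzyloxy)-2-[4-(benzyloxy)phenyl]chroman-4-ol | O[C@H]1C[C@@H](c2ccc(OCc3ccccc3)cc2)Oc2cc(OCc3ccccc3)ccc21
F7 | step 4 | ethyl 2-[(2R)-7-(benzyloxy)-2-[4-(benzyloxy)phenyl]-4-hydroxychroman-4-yl]acetate (both C4 epimers) | CCOC(=O)CC1(O)C[C@H](c2ccc(OCc3ccccc3)cc2)Oc2cc(OCc3ccccc3)ccc21
F8 | step 5 | ethyl 2-[(2R,4S)-7-hydroxy-2-(4-hydroxyphenyl)chroman-4-yl]acetate | CCOC(=O)C[C@@H]1C[C@H](c2ccc(O)cc2)Oc2cc(O)ccc21
A1 | alternative 1 | 1-[4-(benzyloxy)phenyl]-1-(ethynyloxy)-3-[2,4,6-tris(benzyloxy)phenyl]-5-(trimethylsilyl)pent-4-yne, configured as in the SMILES | c1(OCc4ccccc4)cc(OCc4ccccc4)cc(OCc4ccccc4)c1[C@@H](C#C[Si](C)(C)C)C[C@H](c3ccc(OCc4ccccc4)cc3)OC#C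
A2 | alternative 1 | ethynylboronic acid pinacol ester | C#CB1OC(C)(C)C(C)(C)O1
A3 | alternative 1 | cis-2-[4-(benzyloxy)phenyl]-7-(pinacolboryl)-5-(trimethylsilyl)-4-[2,4,6-tris(benzyloxy)phenyl]chroman, configured as in the SMILES | c1(OCc4ccccc4)cc(OCc4ccccc4)cc(OCc4ccccc4)c1[C@@H]2C[C@H](c3ccc(OCc4ccccc4)cc3)Oc3cc(B4OC(C)(C)C(C)(C)O4)cc([Si](C)(C)C)c32
A4 | alternative 2 | 8-dodecanoyl-5,7-dihydroxy-2-(4-hydroxyphenyl)chromenylium | CCCCCCCCCCCC(=O)c1c(O)cc(O)c2ccc(-c3ccc(O)cc3)[o+]c12
A5 | alternative 2 | resorcinol | Oc1cccc(O)c1
A6 | alternative 2 | bridged ketal: rings A and D fused to a 2,8-dioxabicyclo[3.3.1]nonane, 4-hydroxyphenyl on the ketal carbon C2, dodecanoyl on ring D | CCCCCCCCCCCC(=O)c1c(O)cc(O)c2c1O[C@@]3(c4ccc(O)cc4)C[C@@H]2c2ccc(O)cc2O3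
A7 | alternative 3 | [4-(benzyloxy)-2-hydroxyphenyl][2,4,6-tris(benzyloxy)phenyl]methanol | OC(c1ccc(OCc2ccccc2)cc1O)c1c(OCc2ccccc2)cc(OCc2ccccc2)cc1OCc1ccccc1
A8 | alternative 3 | 4-vinylphenol | C=Cc1ccc(O)cc1
A9 | alternative 3 | (2R,4R)-7-(benzyloxy)-2-(4-hydroxyphenyl)-4-[2,4,6-tris(benzyloxy)phenyl]chroman | c1(OCc4ccccc4)cc(OCc4ccccc4)cc(OCc4ccccc4)c1[C@@H]2C[C@H](c3ccc(O)cc3)Oc3cc(OCc4ccccc4)ccc32
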